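**Assumption:** (+)-sclareolide and 3-(furan-3-yl)propanoic acid are taken as catalogue compounds; labdane/drimane numbering is used for all sclareolide-derived carbons (C5 is the stereocenter that ends up in the target).

## Retrosynthetic overview

1. The single stereocenter (S) is bought as C5 of (+)-sclareolide (1). No ring is formed in the route: ring A is kept and ring B is opened.
2. Photochemical key disconnection: the C9–C10 bond of 8α-hydroxydriman-11-al (5) is cut by γ-hydrogen abstraction from C1. This makes the ring olefin and, after retro-aldol, (S)-dihydro-α-ionone (8).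
3. The E-trisubstituted olefin comes from alkyne carboalumination/iodination, giving vinyl iodide (12).
4. Electrochemical key disconnection: the C9–C11 bond joins 12 and 3-(furan-3-yl)propanoic acid (13) by decarboxylative alkenylation, giving furan (15).
5. The furan is the masked (Z)-enediol: singlet-oxygen oxidation, reduction and acetylation give the target (19).

## Route

Step 1
Reactants: 1 (+)-sclareolide
Product: 3 11-hydroxysclareolide (both C11 epimers), via hydroperoxide 2 (not isolated)
Conditions: KN(SiMe3)2, THF, −78 °C; O2, P(OEt)3, −78 → −20 °C; then 1 M HCl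
Reagents that add atoms: dioxygen, O=O
Why: Enolate oxygenation: the lactone enolate is trapped by O2 and the hydroperoxide is reduced in situ by the phosphite; the new C11 center is irrelevant because it is destroyed in step 3.

Step 2
Reactants: 3 11-hydroxysclareolide
Product: 4 13,14,15,16-tetranorlabdane-8α,11,12-triol (ring configuration as in 1)
Conditions: LiAlH4, THF, 0 → 65 °C; H2O/NaOH work-up
Reagents that add atoms: none
Why: Hydride reduction of the lactone to the diol; C5, C8, C9 and C10 are not touched.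

Step 3
Reactants: 4 13,14,15,16-tetranorlabdane-8α,11,12-triol
Product: 5 8α-hydroxydriman-11-al [(1R,2R,4aS,8aS)-2-hydroxy-2,5,5,8a-tetramethyldecahydronaphthalene-1-carbaldehyde]
Conditions: NaIO4, THF–H2O (pH 7), 0 → 20 °C; used crude
Reagents that add atoms: none
Why: Malaprade glycol cleavage of the 11,12-diol; the tertiary 8-OH is 1,3 to C11 and is not cleaved, and the equatorial CHO at C9 is the stable epimer.

Step 4
Reactants: 5 8α-hydroxydriman-11-al
Product: 8 (S)-dihydro-α-ionone [4-[(1S)-2,6,6-trimethylcyclohex-2-en-1-yl]butan-2-one], via enol 6 (not isolated), via seco hydroxy aldehyde 7 (not isolated)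
Conditions: hν (310 nm), degassed t-BuOH–MeCN (1:1), 0.01 M, 20 °C, to about 90 % conversion; then K2CO3 (0.3 equiv), MeOH–H2O, 20 °C
Reagents that add atoms: none
Why: Proposed new method: Norrish type 2 ring scission of a drimane — the n,π* excited C11 aldehyde abstracts the peri, equatorial hydrogen on C1 through a six-membered transition state (the only secondary γ-H within reach, since C7 and C5 sit anti to C11; the competing γ-hydrogens are primary, on the two axial methyl groups), and the 1,4-biradical, once ring A twists enough to line the C9–C10 bond up with the C1 orbital (a twist favoured by loss of the 1,3-diaxial methyl/methyl strain and given time by the hydrogen-bonding solvent, which suppresses back-transfer), cleaves C9–C10 to give the C1=C10 olefin and enol 6, whose aldehyde tautomer 7 loses acetaldehyde by base-catalysed retro-aldol; the closest known reaction type is the Norrish type 2 cleavage of acyclic aliphatic aldehydes and ketones (used on side-chain ketones of labdanes, never to open ring B at C9–C10); no stereocenter is made, C5 of 1 is untouched and becomes the (S) center of 8.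

Step 5
Reactants: 8 (S)-dihydro-α-ionone
Product: 10 (6S)-6-(but-3-yn-1-yl)-1,5,5-trimethylcyclohex-1-ene, via enol phosphate 9 (not isolated)
Conditions: LiN(i-Pr)2 (1.1 equiv), THF, −78 °C; ClP(O)(OEt)2, −78 → 20 °C; LiN(i-Pr)2 (2.3 equiv), −78 → 20 °C
Reagents that add atoms: none
Why: Negishi alkyne synthesis: the kinetic methyl enolate is trapped as the enol phosphate and eliminated to the terminal alkyne; the allylic C5–H is far too weakly acidic to be touched.

Step 6
Reactants: 10 (6S)-6-(but-3-yn-1-yl)-1,5,5-trimethylcyclohex-1-ene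
Product: 12 (6S)-6-[(3E)-4-iodo-3-methylbut-3-en-1-yl]-1,5,5-trimethylcyclohex-1-ene, via alkenylalane 11 (not isolated)
Conditions: AlMe3 (2 equiv), Cp2ZrCl2 (0.25 equiv), CH2Cl2, 0 → 23 °C; then I2, THF, −30 → 0 °C
Reagents that add atoms: trimethylaluminium, C[Al](C)C; iodine, II
Why: Zirconium-catalysed Negishi carboalumination: syn addition of Me–Al puts the methyl on the internal carbon, and iodinolysis with retention gives the E iodide; the trisubstituted ring olefin is inert.

Step 7
Reactants: 12 (6S)-6-[(3E)-4-iodo-3-methylbut-3-en-1-yl]-1,5,5-trimethylcyclohex-1-ene; 13 3-(furan-3-yl)propanoic acid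
Product: 15 3-[(3E)-4-methyl-6-[(1S)-2,6,6-trimethylcyclohex-2-en-1-yl]hex-3-en-1-yl]furan, via NHPI ester 14 (not isolated)
Conditions: 13 (1.8 equiv), N-hydroxyphthalimide, DIC, DMAP (cat.), CH2Cl2, 25 °C, evaporate; then 12, NiCl2·6H2O (20 mol %), 2,2′-bipyridine (20 mol %), AgNO3 (0.3 equiv), DMF, Mg anode/RVC cathode, constant current (about 2.5 F/mol), 25 °C
Reagents that add atoms: none
Why: Nickel-electrocatalytic decarboxylative alkenylation: reduction of the redox-active ester releases CO2 and the primary radical, which the alkenylnickel species from 12 captures with retention of the E geometry; this forms the C9–C11 bond that joins the two fragments.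

Step 8
Reactants: 15 3-[(3E)-4-methyl-6-[(1S)-2,6,6-trimethylcyclohex-2-en-1-yl]hex-3-en-1-yl]furan
Product: 18 (2Z)-2-[(3E)-4-methyl-6-[(1S)-2,6,6-trimethylcyclohex-2-en-1-yl]hex-3-en-1-yl]but-2-ene-1,4-diol, via endoperoxide 16 (not isolated), via enedial 17 (not isolated)
Conditions: O2, tetraphenylporphyrin (cat.), hν (visible), CH2Cl2, −78 °C; Me2S, −78 → −30 °C; then MeOH, CeCl3·7H2O, NaBH4, −78 → 0 °C
Reagents that add atoms: dioxygen, O=O
Why: [4+2] photooxygenation of the furan by singlet oxygen (much faster at −78 °C than the ene reaction of the two trisubstituted olefins), sulfide reduction of the endoperoxide to the cis-enedial and Luche 1,2-reduction; the Z geometry is fixed by the furan ring.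

Step 9
Reactants: 18 (2Z)-2-[(3E)-4-methyl-6-[(1S)-2,6,6-trimethylcyclohex-2-en-1-yl]hex-3-en-1-yl]but-2-ene-1,4-diol
Product: 19 (2Z)-2-[(3E)-4-methyl-6-[(1S)-2,6,6-trimethylcyclohex-2-en-1-yl]hex-3-en-1-yl]but-2-ene-1,4-diyl diacetate (target)
Conditions: Ac2O, pyridine, DMAP (cat.), CH2Cl2, 0 → 20 °C
Reagents that add atoms: acetic anhydride, CC(=O)OC(C)=O
Why: Acyl transfer to both primary allylic alcohols; non-acidic conditions leave the ring olefin and the allylic stereocenter untouched.

## Compound list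

1 | (+)-sclareolide, (3aR,5aS,9aS,9bR) | CC1(C)CCC[C@@]2(C)[C@H]1CC[C@@]1(C)OC(=O)C[C@H]21 | starting material
2 | 11-hydroperoxysclareolide (C11 epimers) | CC1(C)CCC[C@@]2(C)[C@H]1CC[C@@]1(C)OC(=O)C(OO)[C@H]21 | intermediate (not isolated)
3 | 11-hydroxysclareolide (C11 epimers) | CC1(C)CCC[C@@]2(C)[C@H]1CC[C@@]1(C)OC(=O)C(O)[C@H]21 | intermediate
4 | 13,14,15,16-tetranorlabdane-8α,11,12-triol (C11 epimers) | CC1(C)CCC[C@@]2(C)[C@H]1CC[C@@](C)(O)[C@@H]2C(O)CO | intermediate
5 | 8α-hydroxydriman-11-al, (1R,2R,4aS,8aS) | CC1(C)CCC[C@@]2(C)[C@H]1CC[C@@](C)(O)[C@@H]2C=O | intermediate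
6 | (3R)-3-methyl-5-[(1S)-2,6,6-trimethylcyclohex-2-en-1-yl]pent-1-ene-1,3-diol (enol) | OC=C[C@](C)(O)CC[C@@H]1C(C)=CCCC1(C)C | intermediate (not isolated)
7 | (3R)-3-hydroxy-3-methyl-5-[(1S)-2,6,6-trimethylcyclohex-2-en-1-yl]pentanal | O=CC[C@](C)(O)CC[C@@H]1C(C)=CCCC1(C)C | intermediate (not isolated)
8 | (S)-dihydro-α-ionone | CC(=O)CC[C@@H]1C(C)=CCCC1(C)C | intermediate
9 | diethyl 4-[(1S)-2,6,6-trimethylcyclohex-2-en-1-yl]but-1-en-2-yl phosphate | C=C(OP(=O)(OCC)OCC)CC[C@@H]1C(C)=CCCC1(C)C | intermediate (not isolated)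
10 | (6S)-6-(but-3-yn-1-yl)-1,5,5-trimethylcyclohex-1-ene | C#CCC[C@@H]1C(C)=CCCC1(C)C | intermediate
11 | dimethyl[(1E)-2-methyl-4-[(1S)-2,6,6-trimethylcyclohex-2-en-1-yl]but-1-en-1-yl]alane | C[Al](C)/C=C(\C)CC[C@@H]1C(C)=CCCC1(C)C | intermediate (not isolated)
12 | (6S)-6-[(3E)-4-iodo-3-methylbut-3-en-1-yl]-1,5,5-trimethylcyclohex-1-ene | I/C=C(\C)CC[C@@H]1C(C)=CCCC1(C)C | intermediate
13 | 3-(furan-3-yl)propanoic acid | OC(=O)CCc1ccoc1 | starting material
14 | 1,3-dioxoisoindolin-2-yl 3-(furan-3-yl)propanoate | O=C(CCc1ccoc1)ON1C(=O)c2ccccc2C1=O | intermediate (not isolated)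
15 | 3-[(3E)-4-methyl-6-[(1S)-2,6,6-trimethylcyclohex-2-en-1-yl]hex-3-en-1-yl]furan | c1cc(CC/C=C(\C)CC[C@@H]2C(C)=CCCC2(C)C)co1 | intermediate
16 | 5-substituted 2,3,7-trioxabicyclo[2.2.1]hept-5-ene (furan endoperoxide of 15, both bridgehead diastereomers) | C1(=CC2OOC1O2)CC/C=C(\C)CC[C@@H]1C(C)=CCCC1(C)C | intermediate (not isolated)
17 | (2Z)-2-[(3E)-4-methyl-6-[(1S)-2,6,6-trimethylcyclohex-2-en-1-yl]hex-3-en-1-yl]but-2-enedial | O=C/C=C(/CC/C=C(\C)CC[C@@H]1C(C)=CCCC1(C)C)C=O | intermediate (not isolated)
18 | (2Z)-2-[(3E)-4-methyl-6-[(1S)-2,6,6-trimethylcyclohex-2-en-1-yl]hex-3-en-1-yl]but-2-ene-1,4-diol | OC/C=C(/CC/C=C(\C)CC[C@@H]1C(C)=CCCC1(C)C)CO | intermediate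
19 | (2Z)-2-[(3E)-4-methyl-6-[(1S)-2,6,6-trimethylcyclohex-2-en-1-yl]hex-3-en-1-yl]but-2-ene-1,4-diyl diacetate | CC(=O)OC/C=C(/CC/C=C(\C)CC[C@@H]1C(C)=CCCC1(C)C)COC(C)=O | target

## Step count and risks

Total steps: 9. Longest linear sequence: 9 (1 → 19); 13 is bought and enters at step 7.

**Step 4 (the proposed new photochemical ring scission) — most likely to fail.**
- Abstraction from the C10 methyl instead of C1 would give the exocyclic olefin isomer.
- The C1 biradical may revert or close to a cyclobutanol instead of cleaving.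
- Norrish type 1 decarbonylation can compete.
- Ketone 8 itself is photolabile, hence 310 nm light and incomplete conversion.

Fallback, setting out from 5 and coming back at 8, thermal and built from known reaction types: aerobic copper-catalysed deformylation of 5 (CuCl, 2,2′-bipyridine, DABCO, O2, DMF) gives the α-ketol 8α-hydroxy-11-nordriman-9-one F1. NaIO4 in aqueous MeOH cleaves the ketol to the seco keto acid (1S,2S)-1,3,3-trimethyl-2-(3-oxobutyl)cyclohexane-1-carboxylic acid F2, in which C9 has become a carboxyl on C10. Kochi oxidative decarboxylation (Pb(OAc)4, Cu(OAc)2, pyridine, benzene, 80 °C) then gives 8 together with its exocyclic isomer (S)-γ-dihydroionone F3. F3 is removed on AgNO3-impregnated silica or isomerised into 8 with RhCl3·3H2O in ethanol. This is longer and less regioselective, but C5 is never touched.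

**Step 7 (electrochemical decarboxylative alkenylation).**
- Risks are protodeiodination of 12, dimerisation of the radical, and the one-pot ester activation.

Fallback, setting out from 12 (with 14 isolated from 13) and coming back at 15, a redox-neutral organozinc coupling without electrolysis: 12 is converted (t-BuLi, −78 °C; then ZnCl2) into chloro[(1E)-2-methyl-4-[(1S)-2,6,6-trimethylcyclohex-2-en-1-yl]but-1-en-1-yl]zinc F4. F4 is coupled with 14 under NiCl2·6H2O/2,2′-bipyridine catalysis in THF–DMF at 25 °C (decarboxylative Negishi-type alkenylation).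

**Step 8 (singlet oxygen in the presence of two trisubstituted olefins).**
- Risks are ene hydroperoxidation of the olefins and cis-to-trans isomerisation of enedial 17.

Fallback, setting out from 15 and coming back at 18, with no oxidant that can attack the olefins: one-pot lithiation–borylation–oxidation (n-BuLi, THF, −78 → 0 °C; B(OMe)3; then H2O2, Na2CO3) turns the furan into two butenolides. These are 3-[(3E)-4-methyl-6-[(1S)-2,6,6-trimethylcyclohex-2-en-1-yl]hex-3-en-1-yl]furan-2(5H)-one F5 and its 4-substituted regioisomer 4-[(3E)-4-methyl-6-[(1S)-2,6,6-trimethylcyclohex-2-en-1-yl]hex-3-en-1-yl]furan-2(5H)-one F6. Both are reduced by i-Bu2AlH (CH2Cl2, −78 → 0 °C) to the same (Z)-diol 18.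

Further compounds
F1 | step 4 | 8α-hydroxy-11-nordriman-9-one, (2R,4aS,8aS) | CC1(C)CCC[C@@]2(C)[C@H]1CC[C@@](C)(O)C2=O
F2 | step 4 | (1S,2S)-1,3,3-trimethyl-2-(3-oxobutyl)cyclohexane-1-carboxylic acid | CC(=O)CC[C@H]1C(C)(C)CCC[C@]1(C)C(O)=O
F3 | step 4 | (S)-γ-dihydroionone, 4-[(1S)-2,2-dimethyl-6-methylidenecyclohexyl]butan-2-one | CC(=O)CC[C@@H]1C(=C)CCCC1(C)C
F4 | step 7 | chloro[(1E)-2-methyl-4-[(1S)-2,6,6-trimethylcyclohex-2-en-1-yl]but-1-en-1-yl]zinc | Cl[Zn]/C=C(\C)CC[C@@H]1C(C)=CCCC1(C)C
F5 | step 8 | 3-[(3E)-4-methyl-6-[(1S)-2,6,6-trimethylcyclohex-2-en-1-yl]hex-3-en-1-yl]furan-2(5H)-one | O=C1OCC=C1CC/C=C(\C)CC[C@@H]2C(C)=CCCC2(C)C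
F6 | step 8 | 4-[(3E)-4-methyl-6-[(1S)-2,6,6-trimethylcyclohex-2-en-1-yl]hex-3-en-1-yl]furan-2(5H)-one | O=C1OCC(=C1)CC/C=C(\C)CC[C@@H]2C(C)=CCCC2(C)C
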